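The target is cut at the CH2 bridge that joins the enolised acyl-trione ring to the cyclopentane ring. In the cyclopentane, carbinol carbon C-2 adjoins C-1, which carries the bridging CH2, and C-1 adjoins C-5, which carries the isopropenyl group trans to the bridge: these are the carbonyl, α- and β-carbons of cyclopentenone. One rhodium-catalysed operation adds isopropenyl to the β-carbon enantioselectively and aminomethylates the resulting boron enolate at the α-carbon, making both C–C bonds. Its precursor is plain cyclopent-2-en-1-one, used with a B-isopropenyl borane and a methyleneiminium salt. The Mannich base then serves as a latent exo-methylene ketone for Michael union with an enantiopure dearomatised acylphloroglucinol, and methyl addition to the ketone finishes the carbinol.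

Key step: step 2

Assumption: the six-membered ring is one enol tautomer of a 2-acylcyclohexane-1,3,5-trione, so only its quaternary carbon is stereogenic; the sense of induction of both chiral ligands is assigned by analogy, and the antipodal ligand would be used should it prove opposite.

Step 1
Reactants: 1 2-bromopropene
Product: 3 9-(prop-1-en-2-yl)-9-borabicyclo[3.3.1]nonane (B-isopropenyl-9-BBN), via isopropenylmagnesium bromide 2 (not isolated)
Conditions: Mg, Et2O, reflux; then B-methoxy-9-BBN (1.0 M in hexanes), −78 °C → rt; filter, distil under Ar
Reagents that add atoms: B-methoxy-9-BBN (9-methoxy-9-borabicyclo[3.3.1]nonane), COB1C2CCCC1CCC2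
Why: Grignard formation from the vinylic bromide followed by carbon transfer from magnesium to the borinate ester (transmetalation) is the standard entry to B-alkenyl- and B-allyl-9-BBN reagents, MeOMgBr being expected to precipitate from the ether–hexane medium; no stereocentre is formed.

Step 2
Reactants: 3 B-isopropenyl-9-BBN; 4 cyclopent-2-en-1-one; 5 dimethyl(methylene)ammonium iodide (Eschenmoser's salt)
Product: 7 (2S,3S)-2-[(dimethylamino)methyl]-3-(prop-1-en-2-yl)cyclopentan-1-one, via boron enolate 6 (not isolated)
Conditions: [Rh(OMe)(cod)]2 (1.5 mol%), (S)-BINAP (3.3 mol%), 3 (1.2 equiv), toluene, 80 °C; then 5 (1.5 equiv), THF/DMSO, 0 °C → rt; aq. NaHCO3, acid–base extraction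
Reagents that add atoms: none
Why: The monovalent rhodium methoxide takes the isopropenyl group from boron (the sp2 carbon migrating in preference to the bicyclic sp3 carbons), the alkenyl–rhodium–BINAP species carbometalates the enone in the 1,4 sense to an oxa-π-allyl rhodium enolate, and exchange with a second molecule of 3 releases the boron enolate 6 under aprotic conditions, which then attacks the iminium carbon of 5 in a Mannich reaction. The closest known reaction types are the Rh/BINAP-catalysed asymmetric 1,4-addition of B-aryl-9-BBN reagents to cyclic enones that delivers chiral boron enolates, the Rh/BINAP transfer of an isopropenyl group from boron to cyclic enones, and the aminomethylation of enol borinates with dimethyl(methylene)ammonium iodide. No ring is closed. C-3 is set by the (S)-BINAP ligand, which by analogy with aryl transfer should expose the enone face that leads to the (S)-configured β-carbon. C-2 is set by approach of 5 anti to the new isopropenyl group, remains epimerisable to the more stable trans isomer, and is in any case reset in step 6. The step needs 1,4- over 1,2-addition (secured by the soft alkenyl–rhodium), absence of a racemic background (B-alkenyl-9-BBN reagents do not add thermally to enones locked s-trans) and aminomethylation at C-2 and not C-5 (secured because the enolate is created at C-1/C-2 and the covalent B–O enolate should not equilibrate).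

Step 3
Reactants: 7 (2S,3S)-2-[(dimethylamino)methyl]-3-(prop-1-en-2-yl)cyclopentan-1-one
Product: 8 N,N,N-trimethyl-1-[(1S,5S)-2-oxo-5-(prop-1-en-2-yl)cyclopentyl]methanaminium iodide
Conditions: MeI (3 equiv), acetone, 0 °C → rt; Et2O trituration
Reagents that add atoms: iodomethane, CI
Why: Menshutkin N-methylation of the tertiary amine turns NMe2 into the better leaving group NMe3+ under base-free conditions, so neither elimination nor any change at C-3 is expected and the salt should be storable as a solid.

Step 4
Reactants: 9 (R)-2-methylbutanoic acid; 10 2-methylphloroglucinol (2-methylbenzene-1,3,5-triol)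
Product: 12 (2R)-2-methyl-1-(2,4,6-trihydroxy-3-methylphenyl)butan-1-one, via acid chloride 11 (not isolated)
Conditions: (COCl)2, DMF (cat.), CH2Cl2, 0 °C → rt; then 10, AlCl3 (3.5 equiv), CH2Cl2/PhNO2, 0 °C → rt; 1 M HCl
Reagents that add atoms: none
Why: Friedel–Crafts C-acylation of the highly activated triol should occur once at one of the two equivalent free ring positions (the product being deactivated), and the α-stereocentre of the acyl group is expected to survive because no base is present and the acylium ion is captured rapidly at or below room temperature.

Step 5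
Reactants: 12 (2R)-2-methyl-1-(2,4,6-trihydroxy-3-methylphenyl)butan-1-one
Product: 13 (6R)-3,5-dihydroxy-6-methyl-2-[(2R)-2-methylbutanoyl]-6-(3-methylbut-2-en-1-yl)cyclohexa-2,4-dien-1-one
Conditions: Pd2(dba)3·CHCl3 (2.5 mol%), (S,S)-DACH-phenyl Trost ligand (7.5 mol%), methyl prenyl carbonate (1.0 equiv), 1,4-dioxane, rt
Reagents that add atoms: methyl (3-methylbut-2-en-1-yl) carbonate, COC(=O)OCC=C(C)C
Why: Proposed new method: zerovalent palladium ionises the carbonate to a cationic π-prenyl complex and methoxide (after loss of CO2), the phloroglucinolate so formed attacks the unsubstituted allyl terminus through the methyl-bearing ring carbon C-3 (the more electron-rich of the two nucleophilic ring carbons, O-prenyl ethers being re-ionised by palladium), and the chiral pocket of the ligand differentiates the two faces of C-3, whose flanks differ as acyl-bearing versus unsubstituted, so that the quaternary centre is set under catalyst control independently of the remote acyl stereocentre; the closest known reaction types are the palladium-catalysed intermolecular asymmetric allylic dearomatisation of substituted naphthols with this ligand class and the Tsuji–Trost dearomative allylation of acylphloroglucinols.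

Step 6
Reactants: 8 N,N,N-trimethyl-1-[(1S,5S)-2-oxo-5-(prop-1-en-2-yl)cyclopentyl]methanaminium iodide; 13 (6R)-configured acyl trione
Product: 15 (6R)-3,5-dihydroxy-6-methyl-2-[(2R)-2-methylbutanoyl]-6-(3-methylbut-2-en-1-yl)-4-{[(1R,5S)-2-oxo-5-(prop-1-en-2-yl)cyclopentyl]methyl}cyclohexa-2,4-dien-1-one, via exo-methylene ketone 14 (not isolated)
Conditions: 13 (1.0 equiv), 8 (1.15 equiv), K2CO3 (2.5 equiv), MeOH, 0 °C → rt; citric acid to pH 4
Reagents that add atoms: none
Why: Base-induced E1cB loss of trimethylamine unmasks the exo-methylene ketone in the presence of the trionate, whose only C–H ring carbon (C-4, between two enolised carbonyls) adds in a Michael reaction before the enone can isomerise or dimerise; the new α-stereocentre is set under thermodynamic control, K2CO3/MeOH equilibrating it to the arrangement trans to the isopropenyl group, while the quaternary and acyl stereocentres are not enolisable under these conditions.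

Step 7
Reactants: 15 Michael adduct (cyclopentanone)
Product: 16 (6R)-3,5-dihydroxy-4-{[(1R,2S,5S)-2-hydroxy-2-methyl-5-(prop-1-en-2-yl)cyclopentyl]methyl}-6-methyl-2-[(2R)-2-methylbutanoyl]-6-(3-methylbut-2-en-1-yl)cyclohexa-2,4-dien-1-one (CNP0299585.1)
Conditions: MeLi (5 equiv), CeCl3 (5.5 equiv), THF, −78 °C; aq. NH4Cl
Reagents that add atoms: methyllithium (delivered as methylcerium dichloride), [Li]C
Why: Organocerium 1,2-addition: two equivalents of the weakly basic reagent convert the acidic enols into a dianion that shields the trione and acyl carbonyls, and a further equivalent should add to the only remaining ketone from the face anti to the adjacent CH2–trionate arm, setting the tertiary carbinol with OH cis to the arm and CH3 cis to the isopropenyl group, while the low basicity suppresses enolisation and retro-Michael cleavage.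

Compound list
1 | 2-bromopropene | C=C(C)Br | starting material
2 | isopropenylmagnesium bromide | C=C(C)[Mg]Br | intermediate (not isolated)
3 | 9-(prop-1-en-2-yl)-9-borabicyclo[3.3.1]nonane | C=C(C)B1C2CCCC1CCC2 | intermediate
4 | cyclopent-2-en-1-one | O=C1C=CCC1 | starting material
5 | dimethyl(methylene)ammonium iodide | C=[N+](C)C.[I-] | starting material
6 | 9-{[(3S)-3-(prop-1-en-2-yl)cyclopent-1-en-1-yl]oxy}-9-borabicyclo[3.3.1]nonane (boron enolate) | C=C(C)[C@H]1CCC(OB2C3CCCC2CCC3)=C1 | intermediate (not isolated)
7 | (2S,3S)-2-[(dimethylamino)methyl]-3-(prop-1-en-2-yl)cyclopentan-1-one (trans) | C=C(C)[C@H]1CCC(=O)[C@@H]1CN(C)C | intermediate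
8 | N,N,N-trimethyl-1-[(1S,5S)-2-oxo-5-(prop-1-en-2-yl)cyclopentyl]methanaminium iodide | C=C(C)[C@H]1CCC(=O)[C@@H]1C[N+](C)(C)C.[I-] | intermediate
9 | (R)-2-methylbutanoic acid | CC[C@@H](C)C(=O)O | starting material
10 | 2-methylphloroglucinol | Cc1c(O)cc(O)cc1O | starting material
11 | (R)-2-methylbutanoyl chloride | CC[C@@H](C)C(=O)Cl | intermediate (not isolated)
12 | (2R)-2-methyl-1-(2,4,6-trihydroxy-3-methylphenyl)butan-1-one | CC[C@@H](C)C(=O)c1c(O)cc(O)c(C)c1O | intermediate
13 | (6R)-3,5-dihydroxy-6-methyl-2-[(2R)-2-methylbutanoyl]-6-(3-methylbut-2-en-1-yl)cyclohexa-2,4-dien-1-one | CC[C@@H](C)C(=O)C1=C(O)C=C(O)[C@@](C)(CC=C(C)C)C1=O | intermediate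
14 | (3R)-2-methylidene-3-(prop-1-en-2-yl)cyclopentan-1-one | C=C(C)[C@H]1CCC(=O)C1=C | intermediate (not isolated)
15 | (6R)-3,5-dihydroxy-6-methyl-2-[(2R)-2-methylbutanoyl]-6-(3-methylbut-2-en-1-yl)-4-{[(1R,5S)-2-oxo-5-(prop-1-en-2-yl)cyclopentyl]methyl}cyclohexa-2,4-dien-1-one | C=C(C)[C@H]1CCC(=O)[C@@H]1CC1=C(O)[C@@](C)(CC=C(C)C)C(=O)C(C(=O)[C@H](C)CC)=C1O | intermediate
16 | (6R)-3,5-dihydroxy-4-{[(1R,2S,5S)-2-hydroxy-2-methyl-5-(prop-1-en-2-yl)cyclopentyl]methyl}-6-methyl-2-[(2R)-2-methylbutanoyl]-6-(3-methylbut-2-en-1-yl)cyclohexa-2,4-dien-1-one | C=C(C)[C@H]1CC[C@](C)(O)[C@@H]1CC1=C(O)[C@@](C)(CC=C(C)C)C(=O)C(C(=O)[C@H](C)CC)=C1O | target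

Total step count: 7.
Longest linear sequence: 5 steps (steps 1, 2, 3, 6 and 7, from 2-bromopropene); the trione arm takes 2 steps (4 and 5) before the union.

Steps most likely to fail

Step 5 (labelled step). The prenyl group may be delivered to the unsubstituted ring carbon with rearomatisation, a second prenylation may follow, or the ligand may discriminate the two faces of the methyl-bearing carbon poorly, so that both C-6 epimers form. Fallback with known chemistry, setting out from 12: classical alkylative dearomatisation with prenyl bromide (1.0 equiv) and NaOMe in MeOH at 0 °C, as used for mono-C-alkylated acylphloroglucinols, should give 13 together with its C-6 epimer, (6S)-3,5-dihydroxy-6-methyl-2-[(2R)-2-methylbutanoyl]-6-(3-methylbut-2-en-1-yl)cyclohexa-2,4-dien-1-one F1. The strongly acidic triones would be extracted into aqueous NaHCO3 away from the less acidic aromatic by-products, and 13 would be separated from F1 by preparative HPLC on a chiral stationary phase. The route is rejoined at 13.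

Step 2 (key step). Transfer of the α-branched alkenyl group from boron to rhodium may be slow, enantioselectivity may erode at 80 °C, or the boron enolate may be aminomethylated incompletely or twice. Fallback, setting out from 4: conjugate addition of isopropenylmagnesium bromide 2 under CuBr·SMe2 catalysis (5 mol%, THF, −78 °C) without a chiral ligand, followed by trapping of the magnesium enolate with 5, is the established three-component route to trans Mannich bases. It should give 7 as the racemate, that is together with its enantiomer (2R,3R)-2-[(dimethylamino)methyl]-3-(prop-1-en-2-yl)cyclopentan-1-one F2. Resolution by preparative chromatography on a chiral stationary phase returns the route to 7.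

Step 7. Addition may occur on both faces of the ketone, or the acidic trione may consume the reagent and promote enolisation and retro-Michael fragmentation. Fallback, setting out from 15: the two enol hydroxyls are masked with TBSCl and imidazole in DMF to give the bis(tert-butyldimethylsilyl) enol ether of 15 F3. With no acidic proton left and a bulkier arm next to the ketone, this should accept MeLi/CeCl3 (1.5 equiv, THF, −78 °C) at the cyclopentanone only, giving the bis(tert-butyldimethylsilyl) enol ether of 16 F4. Methanolysis of the silyl enol ethers (K2CO3, MeOH, 0 °C) then delivers 16.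

Further compounds
F1 | step 5 | (6S)-3,5-dihydroxy-6-methyl-2-[(2R)-2-methylbutanoyl]-6-(3-methylbut-2-en-1-yl)cyclohexa-2,4-dien-1-one | CC[C@@H](C)C(=O)C1=C(O)C=C(O)[C@](C)(CC=C(C)C)C1=O
F2 | step 2 | (2R,3R)-2-[(dimethylamino)methyl]-3-(prop-1-en-2-yl)cyclopentan-1-one | C=C(C)[C@@H]1CCC(=O)[C@H]1CN(C)C
F3 | step 7 | bis(tert-butyldimethylsilyl) enol ether of 15 | C=C(C)[C@H]1CCC(=O)[C@@H]1CC1=C(O[Si](C)(C)C(C)(C)C)[C@@](C)(CC=C(C)C)C(=O)C(C(=O)[C@H](C)CC)=C1O[Si](C)(C)C(C)(C)C
F4 | step 7 | bis(tert-butyldimethylsilyl) enol ether of 16 | C=C(C)[C@H]1CC[C@](C)(O)[C@@H]1CC1=C(O[Si](C)(C)C(C)(C)C)[C@@](C)(CC=C(C)C)C(=O)C(C(=O)[C@H](C)CC)=C1O[Si](C)(C)C(C)(C)C
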